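I wanted a rule for where a charge of electrophile ends up, so I began from the two runs so far; the winter run is the flask asked about, followed up to its last reading.

common to all: nucleophile 0.104 M

| run | electrophile | free base | remark | time |
|---|---|---|---|---|
| winter | 0.11 M (fed, over 1.5 min) | 0.11 M | the very flask that is asked about, followed so far |  |
| summer | 0.055 M (fed, over 1.5 min) | 0.11 M | run made earlier |  |
| flask | 0.11 M (fed, over 1.5 min) | 0.110 M |  | 2.5 min |

| run | time / s | electrophile / % | target / % |
|---|---|---|---|
| winter | 10.0 | 6.9 | 1.3 |
| winter | 15.0 | 10.0 | 3.3 |
| winter | 25.0 | 15.6 | 5.9 |
| winter | 30.0 | 17.8 | 6.1 |
| winter | 40.0 | 23.3 | 9.2 |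
| winter | 50.0 | 30.2 | 12.2 |
| summer | 10.0 | 6.8 | 1.2 |
| summer | 12.0 | 7.7 | 1.4 |
| summer | 20.0 | 12.7 | 4.1 |
| summer | 30.0 | 18.0 | 7.1 |
| summer | 50.0 | 28.8 | 12.1 |
| summer | 60.0 | 34.2 | 15.6 |

(scatter of a reading: 0.5 percentage points)

- steps that have been proposed: acid set free + free base <-> salt of the base; 2 nucleophile -> self-condensation product; nucleophile + acid set free <-> protonated nucleophile; electrophile + nucleophile -> acid set free + target; electrophile <-> dormant form
- what has gone from electrophile into another species counts as reacted, even if it can come back
- percentages count the whole charge, also what has not yet gone in
- the earlier runs do not show how much of nucleophile is bound; that part of a forecast is a guess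

1. part of the electrophile that has reacted at 2.5 min
2. share of the unused nucleophile that is free and not bound as protonated nucleophile, at 2.5 min

In each run I took what the feed had put in by the last reading and subtracted electrophile and target. The gap per electrophile read 0.464 on average, and I called it the parking ratio, dormant form per electrophile. Once the feed is in and target has stopped rising, the part that is not target divides by one plus this ratio to give the electrophile left, and the rest counts as reacted.

Next I carried a straight line through the winter target readings to the end of the feed, which gave 23.1%. I guessed that target stopped there, so the rule gave 47.5% reacted, and I committed to that.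

The line was the weak link, so I redrew it through the summer run. That gave 24.2% target and 48.3% reacted, and the rule passes on 0.683 of a point for each point of target. The free share of nucleophile the runs do not show, so I gave no number for it.

The forecast said 51% reacted, more than my reckoning, and 70% free, the second a guess; it read the same gap, “so the dormant form equilibrates fast”.

The flask gave 46.9% reacted and 97.0% of the unused nucleophile free, 27 percentage points above the forecast.

    acid set free + free base ⇌ salt of the base, settled at all times (K = 2.60 × 10⁵ /M)
    2 nucleophile → self-condensation product (k = 0.460 /M/s)
    nucleophile + acid set free ⇌ protonated nucleophile, settled at all times (K = 30000 /M)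
    electrophile + nucleophile → acid set free + target (k = 0.640 /M/s)
    electrophile ⇌ dormant form (K = 0.490, k = 0.190 /s)

At 2.50 min the flask held 20.9% target, with 0.29% left of its nucleophile, the limiting reagent, less than the 53% left of its electrophile. The parking ratio turns that target into 46.0% reacted. The neighbour charged with 0.044 M of electrophile reached 30.8% target, which the ratio turns into 52.7%, and that neighbour stood at 53.6%.

The runs are simulated from invented constants; noise was put on by code.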